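## Retrosynthetic overview

1. Eurycomalin A (11) ⇒ its dimethyl ester 10; ester hydrolysis is the last step.
2. 10 ⇒ bis(allylic trichloroacetimidate) 9: a twofold chiral-Brønsted-acid-catalysed SN2′ ring closure (metal-free) makes both dihydrofuran C–O bonds, both isopropenyl groups and both S stereocentres at once.
3. 9 ⇒ bis-prenyl biphenol 6, by (E)-selective allylic oxidation of the prenyl methyl groups and imidate activation.
4. 6 ⇒ biphenol 4 + prenyl bromide 5 (twofold ortho C-prenylation); 4 ⇒ two molecules of methyl 3-bromo-4-hydroxybenzoate 1. The biaryl bond is made first so that no transition metal touches the finished allylic aryl ethers.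
5. Ring order: both benzene rings are bought, the biaryl bond joins them, and the two dihydrofuran rings are closed last and together. The biaryl axis has only two ortho substituents and is not a stereo element.

Assumption: in each twofold step on the symmetric biaryl both identical arms react in the same operation, and the half-converted species is not counted as a separate intermediate.

## Route

Step 1
Reactants: 1 methyl 3-bromo-4-hydroxybenzoate (2 molecules); 2 bis(pinacolato)diboron (0.52 equiv)
Product: 4 dimethyl 6,6′-dihydroxy-[1,1′-biphenyl]-3,3′-dicarboxylate, via pinacol boronate 3 (not isolated)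
Conditions: PdCl2(dppf) (3 mol%), KOAc (3 equiv), 1,4-dioxane, 90 °C; then 2 M aq. K2CO3, 90 °C
Reagents that add atoms: none
Why: One-pot Miyaura borylation/Suzuki–Miyaura homocoupling, in which half of 1 becomes boronate 3 and couples with the remaining 1 once aqueous carbonate is added; free phenols and methyl esters are tolerated and no stereocentre is involved.

Step 2
Reactants: 4 dimethyl 6,6′-dihydroxy-[1,1′-biphenyl]-3,3′-dicarboxylate; 5 prenyl bromide (1-bromo-3-methylbut-2-ene)
Product: 6 dimethyl 6,6′-dihydroxy-5,5′-bis(3-methylbut-2-en-1-yl)-[1,1′-biphenyl]-3,3′-dicarboxylate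
Conditions: NaH (2.2 equiv), toluene, 0 °C to rt; then 5 (2.5 equiv), rt to 50 °C
Reagents that add atoms: prenyl bromide (5), CC(C)=CCBr
Why: Classical ortho C-prenylation of a sodium phenoxide held as a tight ion pair in a non-polar solvent (SN2 at the primary allylic bromide); the para position is blocked by the ester and the other ortho position by the biaryl bond, so only the desired carbon can react, and the O-prenyl ether by-product is removed by chromatography.

Step 3
Reactants: 6 dimethyl 6,6′-dihydroxy-5,5′-bis(3-methylbut-2-en-1-yl)-[1,1′-biphenyl]-3,3′-dicarboxylate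
Product: 7 dimethyl 6,6′-dihydroxy-5,5′-bis[(2E)-4-hydroxy-3-methylbut-2-en-1-yl]-[1,1′-biphenyl]-3,3′-dicarboxylate
Conditions: SeO2 (0.5 equiv), t-BuOOH (5.5 M in decane, 4 equiv), salicylic acid (0.2 equiv), CH2Cl2, 0 °C to rt
Reagents that add atoms: tert-butyl hydroperoxide, CC(C)(C)OO (terminal oxygen source); selenium dioxide, O=[Se]=O (catalytic oxygen carrier)
Why: Riley allylic oxidation under Sharpless catalytic conditions (ene reaction, then [2,3]-sigmatropic shift) oxidises only the (E)-methyl group of a trisubstituted prenyl alkene and so gives the (E)-allylic alcohol; the electron-poor phenols and the esters are inert, and the reaction is stopped before enal formation becomes significant.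

Step 4
Reactants: 7 dimethyl 6,6′-dihydroxy-5,5′-bis[(2E)-4-hydroxy-3-methylbut-2-en-1-yl]-[1,1′-biphenyl]-3,3′-dicarboxylate; 8 trichloroacetonitrile
Product: 9 dimethyl 6,6′-dihydroxy-5,5′-bis{(2E)-3-methyl-4-[(2,2,2-trichloroethanimidoyl)oxy]but-2-en-1-yl}-[1,1′-biphenyl]-3,3′-dicarboxylate (bis-trichloroacetimidate, phenols free)
Conditions: 8 (3 equiv), DBU (0.2 equiv), CH2Cl2, −10 °C; rapid filtration through Et3N-deactivated silica
Reagents that add atoms: trichloroacetonitrile (8), N#CC(Cl)(Cl)Cl
Why: Base-catalysed addition of the primary allylic alcohols to the nitrile (trichloroacetimidate formation); the acidic, electron-poor phenols (pKa about 8) add only reversibly and are recovered free, and the E-alkenes are untouched.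

Step 5
Reactants: 9 dimethyl 6,6′-dihydroxy-5,5′-bis{(2E)-3-methyl-4-[(2,2,2-trichloroethanimidoyl)oxy]but-2-en-1-yl}-[1,1′-biphenyl]-3,3′-dicarboxylate
Product: 10 dimethyl (2S,2′S)-2,2′-di(prop-1-en-2-yl)-2,2′,3,3′-tetrahydro-[7,7′-bi-1-benzofuran]-5,5′-dicarboxylate
Conditions: TRIP [3,3′-bis(2,4,6-triisopropylphenyl)-1,1′-binaphthyl-2,2′-diyl hydrogen phosphate] (10 mol%, its enantiomer chosen for the 2S,2′S product), 4 Å molecular sieves, toluene (0.02 M), −20 °C
Reagents that add atoms: none
Why: Proposed new method: a twofold chiral-phosphoric-acid-catalysed intramolecular syn-SN2′ O-allylation of a phenol, in which the P–OH protonates the imidate nitrogen (trichloroacetamide becomes the leaving group) while the P=O oxygen hydrogen-bonds the phenol OH, so that inside the chiral pocket the phenol oxygen adds 5-exo to the Si face of the alkene CH carbon as the C–O(imidate) bond breaks, which sets C2 as S and unveils the isopropenyl group in the same event (direct SN2 would need a seven-membered ring holding an E-alkene and is not possible); the two ring closures are independent, so the minor sense ends up mainly in the separable meso (2R,2′S) isomer and the (2S,2′S) product is enriched further (Horeau amplification); the closest known reaction type is the chiral-phosphoric-acid-catalysed intramolecular SN2′ amination of allylic trichloroacetimidates by sulfonamide N–H nucleophiles of similar acidity, which to my knowledge has not been extended to phenol oxygen nucleophiles, to 2-isopropenyl-2,3-dihydrobenzofurans or to a double cyclisation.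

Step 6
Reactants: 10 dimethyl (2S,2′S)-2,2′-di(prop-1-en-2-yl)-2,2′,3,3′-tetrahydro-[7,7′-bi-1-benzofuran]-5,5′-dicarboxylate
Product: 11 Eurycomalin A, (2S,2′S)-2,2′-di(prop-1-en-2-yl)-2,2′,3,3′-tetrahydro-[7,7′-bi-1-benzofuran]-5,5′-dicarboxylic acid
Conditions: LiOH·H2O (6 equiv), THF/MeOH/H2O 3:1:1, rt; then 1 M HCl to pH 2
Reagents that add atoms: lithium hydroxide, [Li+].[OH-]
Why: Saponification of both methyl esters (acyl substitution by hydroxide) followed by acidification; the C2 stereocentres bear no acidic hydrogen and the allylic aryl ethers and isopropenyl groups are stable to aqueous hydroxide at room temperature, so the configuration is retained.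

## Compound list

1 | methyl 3-bromo-4-hydroxybenzoate | COC(=O)c1ccc(O)c(Br)c1 | starting material
2 | bis(pinacolato)diboron | CC1(C)OB(OC1(C)C)B1OC(C)(C)C(C)(C)O1 | starting material
3 | methyl 4-hydroxy-3-(4,4,5,5-tetramethyl-1,3,2-dioxaborolan-2-yl)benzoate | COC(=O)c1ccc(O)c(c1)B1OC(C)(C)C(C)(C)O1 | intermediate (not isolated)
4 | dimethyl 6,6′-dihydroxy-[1,1′-biphenyl]-3,3′-dicarboxylate | COC(=O)c1ccc(O)c(c1)-c1cc(ccc1O)C(=O)OC | intermediate
5 | prenyl bromide (1-bromo-3-methylbut-2-ene) | CC(C)=CCBr | starting material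
6 | dimethyl 6,6′-dihydroxy-5,5′-bis(3-methylbut-2-en-1-yl)-[1,1′-biphenyl]-3,3′-dicarboxylate | COC(=O)c1cc(CC=C(C)C)c(O)c(c1)-c1cc(cc(CC=C(C)C)c1O)C(=O)OC | intermediate
7 | dimethyl 6,6′-dihydroxy-5,5′-bis[(2E)-4-hydroxy-3-methylbut-2-en-1-yl]-[1,1′-biphenyl]-3,3′-dicarboxylate | COC(=O)c1cc(C/C=C(\C)CO)c(O)c(c1)-c1cc(cc(C/C=C(\C)CO)c1O)C(=O)OC | intermediate
8 | trichloroacetonitrile | N#CC(Cl)(Cl)Cl | starting material
9 | dimethyl 6,6′-dihydroxy-5,5′-bis{(2E)-3-methyl-4-[(2,2,2-trichloroethanimidoyl)oxy]but-2-en-1-yl}-[1,1′-biphenyl]-3,3′-dicarboxylate | COC(=O)c1cc(C/C=C(\C)COC(=N)C(Cl)(Cl)Cl)c(O)c(c1)-c1cc(cc(C/C=C(\C)COC(=N)C(Cl)(Cl)Cl)c1O)C(=O)OC | intermediate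
10 | dimethyl (2S,2′S)-2,2′-di(prop-1-en-2-yl)-2,2′,3,3′-tetrahydro-[7,7′-bi-1-benzofuran]-5,5′-dicarboxylate | C=C(C)[C@@H]1Cc2cc(C(=O)OC)cc(-c3cc(C(=O)OC)cc4c3O[C@H](C(=C)C)C4)c2O1 | intermediate
11 | Eurycomalin A, (2S,2′S)-2,2′-di(prop-1-en-2-yl)-2,2′,3,3′-tetrahydro-[7,7′-bi-1-benzofuran]-5,5′-dicarboxylic acid | C=C(C)[C@@H]1Cc2cc(C(=O)O)cc(-c3cc(C(=O)O)cc4c3O[C@H](C(=C)C)C4)c2O1 | target

## Step count and risks

Total step count: 6. Longest linear sequence: 6 steps (from 1).

**Step 2 (twofold C-prenylation).** O-Prenylation competes and the electron-poor phenoxide is a weak carbon nucleophile, so the yield of the doubly C-alkylated product may be low. The fallback sets out from 4 and comes back at 6. Compound 4 is brominated at the only activated free positions, ortho to each OH (N-bromosuccinimide, MeCN, 0 °C to rt), to give dimethyl 5,5′-dibromo-6,6′-dihydroxy-[1,1′-biphenyl]-3,3′-dicarboxylate F1. F1 then undergoes a twofold Stille coupling with tributyl(3-methylbut-2-en-1-yl)stannane (Pd(PPh3)4, DMF, 90 °C), which delivers the linear prenyl groups and gives 6.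

**Step 4 (imidate formation beside free phenols).** The acidic phenols may consume the base, add to the nitrile, or trigger a premature racemic ring closure. The fallback sets out from 7 and comes back at 10. The primary allylic hydroxyls of 7 are acylated chemoselectively (methyl chloroformate, pyridine, CH2Cl2, −20 °C) to give dimethyl 6,6′-dihydroxy-5,5′-bis{(2E)-4-[(methoxycarbonyl)oxy]-3-methylbut-2-en-1-yl}-[1,1′-biphenyl]-3,3′-dicarboxylate F2. F2 is cyclised by the known zerovalent-palladium-catalysed asymmetric intramolecular allylic etherification of phenols (Pd2(dba)3·CHCl3, the Trost ligand enantiomer that gives 2S, AcOH, CH2Cl2, rt), which gives 10 directly.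

**Step 5 (the new reaction).** The risks are:
- low nucleophilicity of the para-ester phenol;
- uncatalysed, racemic self-activation of the imidate by the acidic phenol;
- acid-promoted [1,3]-shift of the imidate to the allylic trichloroacetamide;
- an unknown level of induction, with the sense to be established on the first run. At 90% selectivity per ring closure the expected (2S,2′S) : meso : (2R,2′R) ratio is about 90 : 9.5 : 0.25.

The fallback uses known chemistry, keeps a metal-free asymmetric catalytic step, sets out from 6 and comes back at 10: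
- Compound 6 is silylated (TBSCl, imidazole, DMF, rt) to dimethyl 6,6′-bis[(tert-butyldimethylsilyl)oxy]-5,5′-bis(3-methylbut-2-en-1-yl)-[1,1′-biphenyl]-3,3′-dicarboxylate F3.
- Twofold Shi epoxidation of F3 (D-fructose-derived Shi ketone 30 mol% per alkene, Oxone (2KHSO5·KHSO4·K2SO4), K2CO3, Bu4NHSO4, MeCN/dimethoxymethane/aqueous buffer pH 10.5, 0 °C) gives dimethyl 6,6′-bis[(tert-butyldimethylsilyl)oxy]-5,5′-bis{[(2R)-3,3-dimethyloxiran-2-yl]methyl}-[1,1′-biphenyl]-3,3′-dicarboxylate F4.
- Bu4NF (THF, 0 °C to rt) frees the phenoxides, which open the epoxides 5-exo at the secondary carbon with inversion. This gives dimethyl (2S,2′S)-2,2′-bis(2-hydroxypropan-2-yl)-2,2′,3,3′-tetrahydro-[7,7′-bi-1-benzofuran]-5,5′-dicarboxylate F5.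
- Dehydration of the two tertiary alcohols of F5 toward the methyl groups with Burgess reagent (toluene, 60 °C) gives 10.

## Further compounds

F1 | step 2 | dimethyl 5,5′-dibromo-6,6′-dihydroxy-[1,1′-biphenyl]-3,3′-dicarboxylate | COC(=O)c1cc(Br)c(O)c(c1)-c1cc(cc(Br)c1O)C(=O)OC
F2 | step 4 | dimethyl 6,6′-dihydroxy-5,5′-bis{(2E)-4-[(methoxycarbonyl)oxy]-3-methylbut-2-en-1-yl}-[1,1′-biphenyl]-3,3′-dicarboxylate | COC(=O)c1cc(C/C=C(\C)COC(=O)OC)c(O)c(c1)-c1cc(cc(C/C=C(\C)COC(=O)OC)c1O)C(=O)OC
F3 | step 5 | dimethyl 6,6′-bis[(tert-butyldimethylsilyl)oxy]-5,5′-bis(3-methylbut-2-en-1-yl)-[1,1′-biphenyl]-3,3′-dicarboxylate | COC(=O)c1cc(CC=C(C)C)c(O[Si](C)(C)C(C)(C)C)c(c1)-c1cc(cc(CC=C(C)C)c1O[Si](C)(C)C(C)(C)C)C(=O)OC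
F4 | step 5 | dimethyl 6,6′-bis[(tert-butyldimethylsilyl)oxy]-5,5′-bis{[(2R)-3,3-dimethyloxiran-2-yl]methyl}-[1,1′-biphenyl]-3,3′-dicarboxylate | COC(=O)c1cc(C[C@H]2OC2(C)C)c(O[Si](C)(C)C(C)(C)C)c(c1)-c1cc(cc(C[C@H]2OC2(C)C)c1O[Si](C)(C)C(C)(C)C)C(=O)OC
F5 | step 5 | dimethyl (2S,2′S)-2,2′-bis(2-hydroxypropan-2-yl)-2,2′,3,3′-tetrahydro-[7,7′-bi-1-benzofuran]-5,5′-dicarboxylate | CC(C)(O)[C@@H]1Cc2cc(C(=O)OC)cc(-c3cc(C(=O)OC)cc4c3O[C@H](C(C)(C)O)C4)c2O1
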